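**Plan**

- Retrosynthesis: epimerise C5 and remove the C7=C7a unsaturation (Saegusa transform) to reach a bicyclic silyl enol ether. Then cut C3a–C7a and C4–C5 together ([4+2]), then O1–C7a (oxa-Michael), C3a–allyl (allylindation of an alkyne) and C2–C3 (propargylation of the aldehyde).
- Enabling feature: the vinylogous ester O1–C7a=C7–C6(=O) of the cyclohexenone ring, flanked by quaternary C3a and methylene C4, is the retron of a 1-alkoxy-3-silyloxydiene/alkene cycloadduct. O1–C2–C3 of the furan ring is a built-in three-atom tether.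
- Forward: (S)-but-3-yn-2-ol and 3,4,5-trimethoxybenzaldehyde give the anti homopropargylic alcohol, then the 1,4-dienol, then the dienyl ether. The furan ring and the carbocycle arise together in the cycloaddition; oxidation and epimerisation finish the route.
- Stereochemistry: C3 comes from (S)-but-3-yn-2-ol by chirality transfer, C2 from the cyclic anti-selective addition, C3a from the C2/C3-substituted tether in the cycloaddition, and C5 from thermodynamic equilibration.

Key step: step 7

Assumption: locants (O1, C2, C3, C3a, C4–C7, C7a) are those of the benzofuran core of the target. The cycloadduct is carried on as a mixture at C5 and C7a, because C7a becomes sp2 in step 8 and C5 (alpha to the ketone) is equilibrated in step 9 to the isomer with pseudo-equatorial OMe, which is the target configuration.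

**Route**

Step 1
Reactants: 1 (S)-but-3-yn-2-ol
Product: 2 (S)-but-3-yn-2-yl methanesulfonate
Conditions: MsCl, Et3N, CH2Cl2, −78 °C
Reagents that add atoms: methanesulfonyl chloride, CS(=O)(=O)Cl
Why: Standard O-sulfonylation of a secondary propargylic alcohol, which does not touch the C–O bond, so the (S) centre is retained.

Step 2
Reactants: 2 (S)-but-3-yn-2-yl methanesulfonate; 3 3,4,5-trimethoxybenzaldehyde
Product: 5 (1R,2R)-2-methyl-1-(3,4,5-trimethoxyphenyl)but-3-yn-1-ol, via allenylindium reagent 4 (not isolated)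
Conditions: PdCl2(dppf) (5 mol %), InI, THF–HMPA 3:1, rt
Reagents that add atoms: none
Why: Marshall propargylation, in which zerovalent palladium opens the mesylate in an anti SN2' sense, transmetalation gives an axially chiral allenylindium, and its cyclic SE2' addition to the aldehyde transfers the carbinol chirality to the methyl-bearing carbon (R) and places OH and methyl anti (carbinol R); the minor syn isomer is removed by chromatography.

Step 3
Reactants: 5 (1R,2R)-2-methyl-1-(3,4,5-trimethoxyphenyl)but-3-yn-1-ol
Product: 7 (1R,2R)-2-methyl-3-methylidene-1-(3,4,5-trimethoxyphenyl)hex-5-en-1-ol, via alkenylindium adduct 6 (not isolated)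
Conditions: In powder, allyl bromide, DMF, rt (forms (C3H5)3In2Br3); then 5, 100 °C; aq. NH4Cl
Reagents that add atoms: allyl bromide, C=CCBr
Why: Hydroxyl-directed carboindation of a terminal alkynol (Araki allylindation) should deliver allyl to the internal alkyne carbon and indium to the terminal one, so protonolysis gives the 2-substituted 1,4-diene without forming or touching a stereocentre.

Step 4
Reactants: 8 N,2-dimethoxy-N-methylacetamide
Product: 10 1-methoxybut-3-yn-2-one, via magnesium chelate 9 (not isolated)
Conditions: HC≡CMgBr, THF, 0 °C; inverse quench into cold aq. NaHSO4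
Reagents that add atoms: ethynylmagnesium bromide, C#C[Mg]Br
Why: Weinreb ketone synthesis, in which the stable magnesium chelate prevents over-addition and the acidic inverse quench keeps the liberated amine from adding to the ynone.

Step 5
Reactants: 7 (1R,2R)-2-methyl-3-methylidene-1-(3,4,5-trimethoxyphenyl)hex-5-en-1-ol; 10 1-methoxybut-3-yn-2-one
Product: 11 (3E)-1-methoxy-4-{[(1R,2R)-2-methyl-3-methylidene-1-(3,4,5-trimethoxyphenyl)hex-5-en-1-yl]oxy}but-3-en-2-one
Conditions: PMe3 (10 mol %), CH2Cl2, 0 °C to rt
Reagents that add atoms: none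
Why: Phosphine-catalysed oxa-Michael addition of a secondary alcohol to a terminal ynone should give the (E)-β-alkoxy enone without affecting C2 or the skipped diene.

Step 6
Reactants: 11 (3E)-1-methoxy-4-{[(1R,2R)-2-methyl-3-methylidene-1-(3,4,5-trimethoxyphenyl)hex-5-en-1-yl]oxy}but-3-en-2-one
Product: 12 tert-butyl{[(1Z,3E)-1-methoxy-4-{[(1R,2R)-2-methyl-3-methylidene-1-(3,4,5-trimethoxyphenyl)hex-5-en-1-yl]oxy}buta-1,3-dien-2-yl]oxy}dimethylsilane
Conditions: TBSOTf, Et3N, Et2O, −78 to 0 °C
Reagents that add atoms: tert-butyldimethylsilyl trifluoromethanesulfonate, CC(C)(C)[Si](C)(C)OS(=O)(=O)C(F)(F)F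
Why: Soft enolisation of the only enolisable position of the vinylogous ester (the methoxymethyl group), as in the preparation of Danishefsky-type dienes, should give the 2-silyloxy diene with the Z enol ether (OMe cis to OSi, the outside position of the s-cis diene).

Step 7
Reactants: 12 tert-butyl{[(1Z,3E)-1-methoxy-4-{[(1R,2R)-2-methyl-3-methylidene-1-(3,4,5-trimethoxyphenyl)hex-5-en-1-yl]oxy}buta-1,3-dien-2-yl]oxy}dimethylsilane
Product: 13 tert-butyl{[(2R,3R,3aR,5S,7aS)-5-methoxy-3-methyl-3a-(prop-2-en-1-yl)-2-(3,4,5-trimethoxyphenyl)-2,3,3a,4,5,7a-hexahydro-1-benzofuran-6-yl]oxy}dimethylsilane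
Conditions: PhMe (0.01 M), BHT, Et3N (trace), sealed tube, 180 °C
Reagents that add atoms: none
Why: A thermal intramolecular [4+2] cycloaddition of the 1-alkoxy-4-methoxy-3-silyloxy diene with the tethered 1,1-disubstituted alkene forms the C3a–C7a and C4–C5 bonds in one concerted, asynchronous event; the closest known reaction type is the intramolecular Diels–Alder reaction of 2-silyloxy-1,3,8-nonatrienes with unactivated alkenes. The furan ring closes in the 5-exo sense through the O1–C2–C3 tether and the carbocycle closes as the new cyclohexene, so the regiochemistry (oxygenated diene terminus C7a to the substituted alkene carbon) is enforced by the tether. The quaternary centre C3a is set by the C2/C3 stereocentres: only in the trans-fused transition state can the anti-related aryl and methyl groups both lie pseudo-equatorially on the forming furan ring, the aryl turned away from C7 and the methyl away from C4, and bonding of C7a to that alkene face leaves allyl cis to methyl (3aR). The centres C7a and C5 (fixed by the fusion mode and the Z enol ether; drawn for the trans-fused adduct) need no control, because C7a becomes sp2 in step 8 and C5 is equilibrated in step 9. The step needs the 1,1-disubstituted alkene and not the terminal allyl alkene to react, which ring size secures (five- against seven-membered tether ring), and it needs the diene to survive the temperature, which the TBS enol ether, BHT and a trace of amine should secure.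

Step 8
Reactants: 13 tert-butyl{[(2R,3R,3aR,5S,7aS)-5-methoxy-3-methyl-3a-(prop-2-en-1-yl)-2-(3,4,5-trimethoxyphenyl)-2,3,3a,4,5,7a-hexahydro-1-benzofuran-6-yl]oxy}dimethylsilane
Product: 14 (2R,3R,3aR,5S)-5-methoxy-3-methyl-3a-(prop-2-en-1-yl)-2-(3,4,5-trimethoxyphenyl)-3,3a,4,5-tetrahydro-1-benzofuran-6(2H)-one
Conditions: Pd(OAc)2 (1.1 equiv), MeCN, rt
Reagents that add atoms: none
Why: Saegusa–Ito oxidation, in which the palladium enolate formed at C7 can undergo β-hydride elimination only towards C7a, which erases that centre and creates the vinylogous ester O1–C7a=C7–C6(=O); the isolated terminal alkene should not react at room temperature, and the product is kept below 40 °C to avoid Cope migration of the allyl group.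

Step 9
Reactants: 14 (2R,3R,3aR,5S)-5-methoxy-3-methyl-3a-(prop-2-en-1-yl)-2-(3,4,5-trimethoxyphenyl)-3,3a,4,5-tetrahydro-1-benzofuran-6(2H)-one
Product: 15 (2R,3R,3aR,5R)-5-methoxy-3-methyl-3a-(prop-2-en-1-yl)-2-(3,4,5-trimethoxyphenyl)-3,3a,4,5-tetrahydro-1-benzofuran-6(2H)-one
Conditions: DBU (0.2 equiv), PhMe, rt
Reagents that add atoms: none
Why: Base-mediated enolisation of the α-methoxy ketone should equilibrate C5 to the epimer with pseudo-equatorial OMe, trans to the pseudo-axial allyl group (no 1,3-diaxial contact), which is the target; C2, C3 and C3a carry no acidic hydrogen and are untouched.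

**Compound list**

1 | (S)-but-3-yn-2-ol | C#C[C@H](C)O | starting material
2 | (S)-but-3-yn-2-yl methanesulfonate | C#C[C@H](C)OS(C)(=O)=O | intermediate
3 | 3,4,5-trimethoxybenzaldehyde | COc1cc(C=O)cc(OC)c1OC | starting material
4 | (aR)-buta-1,2-dien-1-yl(iodo)indium methanesulfonate (axial chirality from the anti SN2' palladation; the allene axis is not encoded in the SMILES) | CC=C=C[In](I)OS(C)(=O)=O | intermediate
5 | (1R,2R)-2-methyl-1-(3,4,5-trimethoxyphenyl)but-3-yn-1-ol | O[C@@H](c1cc(OC)c(OC)c(OC)c1)[C@@H](C#C)C | intermediate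
6 | (E)-[(3R,4R)-4-hydroxy-3-methyl-2-(prop-2-en-1-yl)-4-(3,4,5-trimethoxyphenyl)but-1-en-1-yl]indium dibromide | O[C@@H](c1cc(OC)c(OC)c(OC)c1)[C@@H](/C(CC=C)=C/[In](Br)Br)C | intermediate
7 | (1R,2R)-2-methyl-3-methylidene-1-(3,4,5-trimethoxyphenyl)hex-5-en-1-ol | O[C@@H](c1cc(OC)c(OC)c(OC)c1)[C@@H](C(=C)CC=C)C | intermediate
8 | N,2-dimethoxy-N-methylacetamide | COCC(=O)N(C)OC | starting material
9 | bromomagnesium 1-methoxy-2-[methoxy(methyl)amino]but-3-yn-2-olate | COCC(C#C)(O[Mg]Br)N(C)OC | intermediate
10 | 1-methoxybut-3-yn-2-one | COCC(=O)C#C | intermediate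
11 | (3E)-1-methoxy-4-{[(1R,2R)-2-methyl-3-methylidene-1-(3,4,5-trimethoxyphenyl)hex-5-en-1-yl]oxy}but-3-en-2-one | COCC(=O)/C=C/O[C@@H](c1cc(OC)c(OC)c(OC)c1)[C@@H](C(=C)CC=C)C | intermediate
12 | tert-butyl{[(1Z,3E)-1-methoxy-4-{[(1R,2R)-2-methyl-3-methylidene-1-(3,4,5-trimethoxyphenyl)hex-5-en-1-yl]oxy}buta-1,3-dien-2-yl]oxy}dimethylsilane | CO/C=C(O[Si](C)(C)C(C)(C)C)/C=C/O[C@@H](c1cc(OC)c(OC)c(OC)c1)[C@@H](C(=C)CC=C)C | intermediate
13 | tert-butyl{[(2R,3R,3aR,5S,7aS)-5-methoxy-3-methyl-3a-(prop-2-en-1-yl)-2-(3,4,5-trimethoxyphenyl)-2,3,3a,4,5,7a-hexahydro-1-benzofuran-6-yl]oxy}dimethylsilane (trans-fused adduct; its C5/C7a epimers with the same 3aR centre are carried along) | C=CC[C@]12C[C@H](OC)C(O[Si](C)(C)C(C)(C)C)=C[C@@H]1O[C@@H](c1cc(OC)c(OC)c(OC)c1)[C@@H]2C | intermediate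
14 | (2R,3R,3aR,5S)-5-methoxy-3-methyl-3a-(prop-2-en-1-yl)-2-(3,4,5-trimethoxyphenyl)-3,3a,4,5-tetrahydro-1-benzofuran-6(2H)-one (5-epimer of the target) | C=CC[C@]12C[C@H](OC)C(=O)C=C1O[C@@H](c1cc(OC)c(OC)c(OC)c1)[C@@H]2C | intermediate
15 | (2R,3R,3aR,5R)-5-methoxy-3-methyl-3a-(prop-2-en-1-yl)-2-(3,4,5-trimethoxyphenyl)-3,3a,4,5-tetrahydro-1-benzofuran-6(2H)-one | C=CC[C@]12C[C@@H](OC)C(=O)C=C1O[C@@H](c1cc(OC)c(OC)c(OC)c1)[C@@H]2C | target

**Step count and risks**

Total step count: 9. Longest linear sequence: 8 steps (steps 1, 2, 3, 5, 6, 7, 8, 9; step 4 makes the ynone on a side branch).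

Steps most likely to fail:

1. Step 7. The unactivated, 1,1-disubstituted alkene may cycloadd too slowly, so that the silyl dienol ether is lost thermally first. The cis-fused transition state may also compete and erode facial selectivity at C3a. The fallback sets out from 5 and comes back at 15, and forms the quaternary centre by substrate-controlled lactone alkylation instead. Ruthenium-catalysed cycloisomerisation–oxidation of 5 (CpRuCl(cod), tri(2-furyl)phosphine, N-hydroxysuccinimide, NaHCO3, DMF–H2O, 95 °C) would give (4R,5R)-4-methyl-5-(3,4,5-trimethoxyphenyl)oxolan-2-one F1. Enolisation with LiN(iPr)2 and allyl bromide, which should enter anti to the methyl group, would give (3R,4R,5R)-4-methyl-3-(prop-2-en-1-yl)-5-(3,4,5-trimethoxyphenyl)oxolan-2-one F2. A second enolisation and Michael addition to 3-methoxybut-3-en-2-one, again anti to methyl so that allyl ends cis to it, would give (3R,4R,5R)-3-(2-methoxy-3-oxobutyl)-4-methyl-3-(prop-2-en-1-yl)-5-(3,4,5-trimethoxyphenyl)oxolan-2-one F3. LiN(SiMe3)2 would then effect an intramolecular Claisen condensation of the methyl ketone onto the lactone carbonyl, and mild acid (PPTS) would re-close the liberated benzylic alcohol onto the 1,3-dione with loss of water and equilibrate C5, giving 15.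

2. Step 3. The allyl group may add with the wrong regiochemistry, or the electron-rich benzylic alcohol may ionise under the Lewis-acidic indium halides at 100 °C. The fallback sets out from 5 and comes back at 7 without a new intermediate: a ruthenium-catalysed alkene–alkyne (Alder-ene) coupling of 5 with propene ([CpRu(MeCN)3]PF6, acetone, rt). This builds the same 2-substituted 1,4-diene by metallacycle formation and β-hydride elimination at room temperature, under non-ionising conditions.

3. Step 8. Transmetalation of the hindered TBS enol ether to palladium may be slow, which would leave time for attack at the allyl alkene or for β-alkoxide elimination that opens the furan ring. The fallback sets out from 13 and comes back at 14. PhSeCl (CH2Cl2, −78 °C) should select the silyl enol ether and give (2R,3R,3aR,5S,7aR)-5-methoxy-3-methyl-7-(phenylselanyl)-3a-(prop-2-en-1-yl)-2-(3,4,5-trimethoxyphenyl)hexahydro-1-benzofuran-6(2H)-one F4. H2O2 with pyridine at 0 °C would give the selenoxide, (2R,3R,3aR,5S,7aR)-5-methoxy-3-methyl-7-(phenylseleninyl)-3a-(prop-2-en-1-yl)-2-(3,4,5-trimethoxyphenyl)hexahydro-1-benzofuran-6(2H)-one F5. Its syn elimination can only take the C7a hydrogen and leads to 14.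

Further compounds
F1 | step 7 | (4R,5R)-4-methyl-5-(3,4,5-trimethoxyphenyl)oxolan-2-one | O1[C@@H](c2cc(OC)c(OC)c(OC)c2)[C@@H](CC1=O)C
F2 | step 7 | (3R,4R,5R)-4-methyl-3-(prop-2-en-1-yl)-5-(3,4,5-trimethoxyphenyl)oxolan-2-one | O1[C@@H](c2cc(OC)c(OC)c(OC)c2)[C@@H]([C@@H](CC=C)C1=O)C
F3 | step 7 | (3R,4R,5R)-3-(2-methoxy-3-oxobutyl)-4-methyl-3-(prop-2-en-1-yl)-5-(3,4,5-trimethoxyphenyl)oxolan-2-one (mixture at the methoxy carbon) | O1[C@@H](c2cc(OC)c(OC)c(OC)c2)[C@@H]([C@@](CC=C)(CC(OC)C(C)=O)C1=O)C
F0 | step 3 | none | none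
F4 | step 8 | (2R,3R,3aR,5S,7aR)-5-methoxy-3-methyl-7-(phenylselanyl)-3a-(prop-2-en-1-yl)-2-(3,4,5-trimethoxyphenyl)hexahydro-1-benzofuran-6(2H)-one | C=CC[C@]12C[C@H](OC)C(=O)C([Se]c3ccccc3)[C@@H]1O[C@@H](c1cc(OC)c(OC)c(OC)c1)[C@@H]2C
F5 | step 8 | (2R,3R,3aR,5S,7aR)-5-methoxy-3-methyl-7-(phenylseleninyl)-3a-(prop-2-en-1-yl)-2-(3,4,5-trimethoxyphenyl)hexahydro-1-benzofuran-6(2H)-one | C=CC[C@]12C[C@H](OC)C(=O)C([Se](=O)c3ccccc3)[C@@H]1O[C@@H](c1cc(OC)c(OC)c(OC)c1)[C@@H]2C
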